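Per unit of concentration, dissolved substrate attacks target faster than it attacks partner, 330 /M/h against 190 /M/h.

    solid substrate ⇌ dissolved substrate, rate k1*(cs1 - [dissolved substrate]) while solid is left; crystals form when [dissolved substrate] > cs1 (cs1 = 18 mM, k1 = 0.54 /h)
    dissolved substrate + partner → target (k2 = 190 /M/h)
    dissolved substrate + target → side product (k3 = 330 /M/h)
    solid product ⇌ target, rate k4*(cs4 - [target]) while solid is left; crystals form when [target] > cs4 (cs4 = 2.0 mM, k4 = 23 /h)
    2 partner → self-condensation product (k5 = 21 /M/h)
    partner + protic impurity → quenched reagent (k6 = 27 /M/h)

solid substrate 43 mM; partner 38.7 mM; protic impurity 12.9 mM; time 3.0 h

- amount of target and solid product together at 3.0 h, in percent of the solid substrate charged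
- concentration of dissolved substrate in solution at 3.0 h, in percent of saturation

- percentages count the solid substrate that a species holds: one side product counts as two
- target is meant together with its solid product
- where a step has two of a species, its rate is k times that concentration squared, and two are used at each turn
- solid, in amounts per volume of the solution: solid substrate, solid product
- at the start none of the solid substrate is in solution
- dissolved substrate means what is dissolved; the solid is not counted in it
- run time (flask): 3.0 h

With target in solution held at its solubility by its solid, the making and the loss of target balance at the turning level of partner, which is the selectivity factor times that solubility:

turning level = side constant × solubility of target / making constant = 3.47 mM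

Above this level target grows, and below it target shrinks. Solid substrate feeds the solution at 9.72 mM/h at best, and self-condensation drops below that feed at a crossing level of 15.2 mM of partner. Partner above the crossing is counted as lost, and partner below it as going to target, so the gain down to the turning level is:

peak = crossing − turning − turning × ln(crossing / turning) = 6.61 mM

This gives the bound from above, 15.4%.

Step 6 takes partner at 0.348 /h with protic impurity held at its charge, and together with self-condensation, step 2 set aside, that brings partner to the crossing in about 0.692 h. With the feed at its best going into partner, the turning level follows about 1.21 h later, which leaves about 1.10 h. Dissolved substrate stays under the level where feed balances the side step, 8.10 mM, so 45.0%. At the turning level itself it stands lower, which gives 29.0%.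

turnovers of partner left = making constant × that level × time left = 1.69

Each turnover costs target one turning level, and the partner used in those turnovers still makes 2.84 mM, so the estimate from the ceiling comes to 8.28%. A ceiling less a loss is no floor, so for the yield this reckoning gives a bound from above and an estimate, but no bound from below.

The forecast gives 13% and 31%, with target “held near 2 mM by its solid”. Its yield stands under the ceiling and above the estimate, and its saturation lies between the two bounds.

The flask gives 9.24% and 33.8%. Side product then holds 31.4% of the solid substrate charged. Partner in this flask stands at 0.927 mM, below the turning level of 3.47 mM. In the neighbour flask charged with 150 mM of partner, partner at 3.00 h is down to 2.08 mM, also below that level, with target and solid product together at 20.6%.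

The constants used here were chosen freely; no experiment stands behind them.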